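**Retrosynthetic overview**

Ring labels: A = trioxygenated ring, B = para-phenylene ring, C = monophenol ring (C1 ethano bridge to B, C2 oxygen to D, C3 free OH), D = ortho-disubstituted ring without OH.
Feature used: on ring C the free C3–OH stands directly beside C2, the carbon bound to the ring D oxygen. This ortho hydroxy/aryloxy pair is what an ortho-quinone carbene leaves behind after insertion into a phenol O–H bond.
Disconnections: (1) the two ring A O–CH3 bonds (BBr3, last step); (2) the ring C C2–O(ring D) bond, opened to a seco ortho-quinone diazide carrying the free ring D phenol. Closing this bond forms the only new ring, the 17-membered macrocycle.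
(3) The diazide goes back to a 2-aminophenol. The aminophenol goes back to a nitro bis-stilbene, which a single hydrogenation converts (two C=C, NO2, two O-benzyl groups).
(4) The chain is assembled D to A to B to C: Wittig (ring D ylide, ring A aldehyde), SNAr of the ring A phenol on 4-fluorobenzaldehyde, Wittig (ring B ylide, ring C 2-nitrobenzaldehyde). All four arenes are bought.

Key step: step 11

Assumption: both Wittig olefinations are expected to give E/Z mixtures that are carried on unseparated because step 9 erases the geometry; names and SMILES show the E isomers.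

**Route**

Step 1
Reactants: 1 2-hydroxybenzyl alcohol (salicyl alcohol)
Product: 2 2-(benzyloxy)benzyl alcohol
Conditions: BnBr (1.05 equiv), K2CO3, acetone, reflux
Reagents that add atoms: benzyl bromide, BrCc1ccccc1
Why: Williamson ether synthesis: K2CO3 deprotonates only the phenol (pKa about 10) and not the benzylic alcohol, so benzylation should occur at the ring D oxygen alone.

Step 2
Reactants: 2 2-(benzyloxy)benzyl alcohol
Product: 3 [2-(benzyloxy)benzyl]triphenylphosphonium bromide
Conditions: PPh3·HBr (1.0 equiv), MeCN, reflux
Reagents that add atoms: triphenylphosphine hydrobromide, [Br-].c1ccc(cc1)[PH+](c1ccccc1)c1ccccc1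
Why: Direct conversion of a benzylic alcohol into its phosphonium salt with PPh3·HBr, helped by the ortho alkoxy group that stabilises positive charge at the benzylic carbon, under acidity too weak to cleave an aryl benzyl ether.

Step 3
Reactants: 3 [2-(benzyloxy)benzyl]triphenylphosphonium bromide; 4 3-hydroxy-4,5-dimethoxybenzaldehyde
Product: 6 5-[(E)-2-(2-(benzyloxy)phenyl)ethenyl]-2,3-dimethoxyphenol, via ring D ylide 5 (not isolated)
Conditions: 3 (1.1 equiv), KOtBu (2.2 equiv), THF, 0 °C; then 4, 0 °C to rt; 1 M HCl work-up
Reagents that add atoms: none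
Why: Wittig olefination with a semistabilised benzylic ylide; the extra equivalent of base holds the ring A hydroxyl as a phenoxide that stands meta to the formyl group and so cannot deactivate it by conjugation, and the E/Z outcome is of no consequence.

Step 4
Reactants: 6 5-[(E)-2-(2-(benzyloxy)phenyl)ethenyl]-2,3-dimethoxyphenol; 7 4-fluorobenzaldehyde
Product: 8 4-{5-[(E)-2-(2-(benzyloxy)phenyl)ethenyl]-2,3-dimethoxyphenoxy}benzaldehyde
Conditions: K2CO3, DMF, 120 °C
Reagents that add atoms: none
Why: Nucleophilic aromatic substitution by addition–elimination: the only free phenoxide of 6 displaces the fluoride activated by the para formyl group, while the benzyl ether and the stilbene are inert to carbonate in DMF.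

Step 5
Reactants: 8 4-{5-[(E)-2-(2-(benzyloxy)phenyl)ethenyl]-2,3-dimethoxyphenoxy}benzaldehyde
Product: 9 (4-{5-[(E)-2-(2-(benzyloxy)phenyl)ethenyl]-2,3-dimethoxyphenoxy}phenyl)methanol
Conditions: NaBH4, THF–MeOH, 0 °C; H2O work-up
Reagents that add atoms: none
Why: Borohydride reduction of an aromatic aldehyde, which touches neither the stilbene nor any of the ethers.

Step 6
Reactants: 9 (4-{5-[(E)-2-(2-(benzyloxy)phenyl)ethenyl]-2,3-dimethoxyphenoxy}phenyl)methanol
Product: 10 (4-{5-[(E)-2-(2-(benzyloxy)phenyl)ethenyl]-2,3-dimethoxyphenoxy}benzyl)triphenylphosphonium bromide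
Conditions: PPh3·HBr (1.0 equiv), MeCN, reflux
Reagents that add atoms: triphenylphosphine hydrobromide, [Br-].c1ccc(cc1)[PH+](c1ccccc1)c1ccccc1
Why: Phosphonium salt formation from a benzylic alcohol with PPh3·HBr, favoured here by the para aryloxy donor, with water as the only by-product and no intermediate halide to isolate.

Step 7
Reactants: 11 3-hydroxy-2-nitrobenzaldehyde
Product: 12 3-(benzyloxy)-2-nitrobenzaldehyde
Conditions: BnBr, K2CO3, DMF, 60 °C
Reagents that add atoms: benzyl bromide, BrCc1ccccc1
Why: Williamson ether synthesis on the acidic ortho-nitrophenol, whose weakly nucleophilic phenoxide needs a dipolar aprotic solvent and gentle heating; the benzyl group is chosen because step 9 removes it without an extra operation.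

Step 8
Reactants: 10 (4-{5-[(E)-2-(2-(benzyloxy)phenyl)ethenyl]-2,3-dimethoxyphenoxy}benzyl)triphenylphosphonium bromide; 12 3-(benzyloxy)-2-nitrobenzaldehyde
Product: 14 1-(benzyloxy)-3-[(E)-2-(4-{5-[(E)-2-(2-(benzyloxy)phenyl)ethenyl]-2,3-dimethoxyphenoxy}phenyl)ethenyl]-2-nitrobenzene, via ring B ylide 13 (not isolated)
Conditions: K2CO3 (excess), 18-crown-6 (cat.), CH2Cl2, reflux
Reagents that add atoms: none
Why: Wittig olefination under mild solid–liquid carbonate conditions, in which the very electrophilic 2-nitrobenzaldehyde traps the semistabilised ylide as it forms and no strong base is present that could attack the nitroarene.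

Step 9
Reactants: 14 nitro bis-stilbene bis(benzyl ether)
Product: 15 2-amino-3-[2-(4-{5-[2-(2-hydroxyphenyl)ethyl]-2,3-dimethoxyphenoxy}phenyl)ethyl]phenol
Conditions: H2 (3 bar), 10% Pd/C, THF–MeOH, rt; filtered under Ar and used at once
Reagents that add atoms: none
Why: Heterogeneous catalytic hydrogenation and hydrogenolysis: Pd/C should saturate both stilbene double bonds, reduce the nitro group to the amine and cleave both aryl benzyl ethers in one operation, whereas the methyl ethers and the diaryl ether are inert.

Step 10
Reactants: 15 2-amino-3-[2-(4-{5-[2-(2-hydroxyphenyl)ethyl]-2,3-dimethoxyphenoxy}phenyl)ethyl]phenol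
Product: 17 6-diazo-5-[2-(4-{5-[2-(2-hydroxyphenyl)ethyl]-2,3-dimethoxyphenoxy}phenyl)ethyl]cyclohexa-2,4-dien-1-one (seco ortho-quinone diazide; ring D phenol free), via diazonium chloride 16 (not isolated)
Conditions: isoamyl nitrite (1.0 equiv), HCl (2.5 equiv, 2 M in Et2O), EtOH–THF, −5 °C, dark; then cold CH2Cl2/sat. aq. NaHCO3, 0 °C; kept as a cold, dried CH2Cl2 solution
Reagents that add atoms: isoamyl nitrite (3-methylbutyl nitrite), CC(C)CCON=O
Why: Diazotisation of a 2-aminophenol followed by deprotonation to the ortho-quinone diazide: with one equivalent of nitrite N-nitrosation of the amine outruns C-nitrosation of the ring D phenol, and bicarbonate removes only the hydroxyl proton next to the diazonium group (pKa near 4), so the ring D phenol (pKa about 10) stays neutral and does not enter azo coupling.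

Step 11
Reactants: 17 seco ortho-quinone diazide
Product: 20 ring A di-O-methyl ether of the target (17-membered macrocycle; ring C phenol free), via dirhodium carbenoid 18 (not isolated), via oxonium phenolate 19 (not isolated)
Conditions: Rh2(OAc)4 (5 mol%), 4 Å MS, CH2Cl2, 40 °C, Ar, dark; 17 in CH2Cl2 (syringe held at 0 °C) added over 12 h, final concentration about 0.5 mM
Reagents that add atoms: none
Why: Proposed new method: Rh2(OAc)4 should take N2 out of 17 to give the electrophilic carbenoid 18 at C2 of ring C; the ring D phenol oxygen adds to this carbon, the dirhodium unit departs as ring C regains aromaticity in the oxonium phenolate 19, and a proton shift from the oxonium oxygen to the neighbouring phenolate oxygen delivers 20, so that the hindered diaryl ether and its ortho hydroxyl arise together without protection of that oxygen. The closest known reaction types are the dirhodium-catalysed O–H insertion of alpha-diazocarbonyl compounds into phenols and alcohols, the carbenoid arylation and cycloaddition chemistry of quinone diazides, and the macrocyclisations of long-chain diazo esters by remote carbenoid capture; a phenol O–H insertion of a monocyclic ortho-quinone diazide, and its use as a ring closure, has not been shown. The single ring formed, the 17-membered macrocycle, closes head to tail by C–O bond formation, formally a 17-exo attack with respect to the Rh=C bond that is broken, and no stereocentre is created. The step needs O–H insertion to beat (a) attack on arene carbons, (b) Wolff ring contraction and (c) intermolecular insertion: the phenol oxygen is the only heteroatom nucleophile in 17 and a better one than any arene carbon, metal catalysis at 40 °C in the dark in a non-aromatic solvent avoids the free carbene and hence the ring contraction, and slow addition into a large volume keeps the diazide concentration far below the effective molarity expected for the ring closure. The nearest arene, ring B, could be reached only through a six-membered transition state in which the two-carbon tether holds it close to the plane of ring C, where the dirhodium unit sits, and not over the perpendicular acceptor lobe of the carbenoid carbon, and its positions next to the tether are merely meta to the ring B oxygen. In CH2Cl2 the ring D O–H should also hydrogen-bond to the strongly polarised, phenolate-like carbonyl oxygen of the diazide, which places the nucleophilic oxygen beside the carbon that becomes the carbenoid.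

Step 12
Reactants: 20 ring A di-O-methyl ether of the target
Product: 21 target CNP0290892.0 (macrocyclic bis(bibenzyl) with ring A catechol and ring C phenol)
Conditions: BBr3 (6 equiv), CH2Cl2, −78 °C to rt; then H2O, 0 °C
Reagents that add atoms: none
Why: Aryl methyl ether cleavage with BBr3, in which bromide attacks the methyl carbon of the boron-complexed ether, whereas the two diaryl ether oxygens carry no sp3 carbon and should survive.

**Compound list**

1 | 2-hydroxybenzyl alcohol (salicyl alcohol) | OCc1ccccc1O | starting material
2 | 2-(benzyloxy)benzyl alcohol | OCc1ccccc1OCc1ccccc1 | intermediate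
3 | [2-(benzyloxy)benzyl]triphenylphosphonium bromide | [Br-].C(c1ccccc1OCc1ccccc1)[P+](c1ccccc1)(c1ccccc1)c1ccccc1 | intermediate
4 | 3-hydroxy-4,5-dimethoxybenzaldehyde | COc1cc(C=O)cc(O)c1OC | starting material
5 | ring D ylide, [2-(benzyloxy)benzylidene]triphenylphosphorane (not isolated) | C(c1ccccc1OCc1ccccc1)=P(c1ccccc1)(c1ccccc1)c1ccccc1 | intermediate
6 | 5-[(E)-2-(2-(benzyloxy)phenyl)ethenyl]-2,3-dimethoxyphenol | COc1cc(/C=C/c2ccccc2OCc2ccccc2)cc(O)c1OC | intermediate
7 | 4-fluorobenzaldehyde | O=Cc1ccc(F)cc1 | starting material
8 | 4-{5-[(E)-2-(2-(benzyloxy)phenyl)ethenyl]-2,3-dimethoxyphenoxy}benzaldehyde | COc1cc(/C=C/c2ccccc2OCc2ccccc2)cc(Oc2ccc(C=O)cc2)c1OC | intermediate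
9 | (4-{5-[(E)-2-(2-(benzyloxy)phenyl)ethenyl]-2,3-dimethoxyphenoxy}phenyl)methanol | COc1cc(/C=C/c2ccccc2OCc2ccccc2)cc(Oc2ccc(CO)cc2)c1OC | intermediate
10 | (4-{5-[(E)-2-(2-(benzyloxy)phenyl)ethenyl]-2,3-dimethoxyphenoxy}benzyl)triphenylphosphonium bromide | COc1cc(/C=C/c2ccccc2OCc2ccccc2)cc(Oc2ccc(C[P+](c3ccccc3)(c3ccccc3)c3ccccc3)cc2)c1OC.[Br-] | intermediate
11 | 3-hydroxy-2-nitrobenzaldehyde | O=Cc1cccc(O)c1[N+](=O)[O-] | starting material
12 | 3-(benzyloxy)-2-nitrobenzaldehyde | O=Cc1cccc(OCc2ccccc2)c1[N+](=O)[O-] | intermediate
13 | ring B ylide, benzylidenephosphorane derived from 10 (not isolated) | COc1cc(/C=C/c2ccccc2OCc2ccccc2)cc(Oc2ccc(C=P(c3ccccc3)(c3ccccc3)c3ccccc3)cc2)c1OC | intermediate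
14 | 1-(benzyloxy)-3-[(E)-2-(4-{5-[(E)-2-(2-(benzyloxy)phenyl)ethenyl]-2,3-dimethoxyphenoxy}phenyl)ethenyl]-2-nitrobenzene | COc1cc(/C=C/c2ccccc2OCc2ccccc2)cc(Oc2ccc(/C=C/c3cccc(OCc4ccccc4)c3[N+](=O)[O-])cc2)c1OC | intermediate
15 | 2-amino-3-[2-(4-{5-[2-(2-hydroxyphenyl)ethyl]-2,3-dimethoxyphenoxy}phenyl)ethyl]phenol | COc1cc(CCc2ccccc2O)cc(Oc2ccc(CCc3cccc(O)c3N)cc2)c1OC | intermediate
16 | 2-hydroxy-6-[2-(4-{5-[2-(2-hydroxyphenyl)ethyl]-2,3-dimethoxyphenoxy}phenyl)ethyl]benzenediazonium chloride (not isolated) | COc1cc(CCc2ccccc2O)cc(Oc2ccc(CCc3cccc(O)c3[N+]#N)cc2)c1OC.[Cl-] | intermediate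
17 | 6-diazo-5-[2-(4-{5-[2-(2-hydroxyphenyl)ethyl]-2,3-dimethoxyphenoxy}phenyl)ethyl]cyclohexa-2,4-dien-1-one (seco ortho-quinone diazide, key-step precursor) | [N-]=[N+]=C1C(=O)C=CC=C1CCc1ccc(cc1)Oc1cc(CCc2ccccc2O)cc(OC)c1OC | intermediate
18 | dirhodium carbenoid of 17, Rh2(OAc)4 bound at C2 of ring C, acetates written as ions (not isolated) | CC(=O)[O-].CC(=O)[O-].CC(=O)[O-].CC(=O)[O-].[Rh+2].[Rh+2]=C1C(=O)C=CC=C1CCc1ccc(cc1)Oc1cc(CCc2ccccc2O)cc(OC)c1OC | intermediate
19 | macrocyclic oxonium phenolate, protonated diaryl ether oxygen beside the ring C phenolate (not isolated) | COc1cc2cc(c1OC)Oc1ccc(cc1)CCc1cccc([O-])c1[OH+]c1ccccc1CC2 | intermediate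
20 | macrocyclic ring A dimethyl ether with free ring C phenol (key-step product) | COc1cc2cc(c1OC)Oc1ccc(cc1)CCc1cccc(O)c1Oc1ccccc1CC2 | intermediate
21 | CNP0290892.0 | Oc1cc2cc(c1O)Oc1ccc(cc1)CCc1cccc(O)c1Oc1ccccc1CC2 | target

**Totals and risks**

Total step count: 12. Longest linear sequence: 11 steps (steps 1–6 and 8–12, from 1).

**1. Step 11 (carbenoid O–H insertion macrocyclisation).**

- What may go wrong: capture of the carbenoid by arene carbons instead of the phenol oxygen, ring contraction after uncatalysed loss of nitrogen, intermolecular insertion leading to oligomerisation (including insertion into the phenol of product already formed), or capture by traces of water.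
- Fallback, known chemistry only: it sets out from 9 and comes back to the route at 21. The hindered ether is made intermolecularly and the ring closure moves to the ring B–ring C bridge.
- Hydrogenation of 9 (H2, 1 bar, Pd/C, neutral EtOAc, stopped once the stilbene and the benzyl ether are consumed so that the benzylic alcohol is kept) should give the phenol alcohol F1.
- SNAr of its ring D phenoxide on purchased 2-fluoro-3-methoxybenzaldehyde (K2CO3, DMF, 140 °C), whose ortho formyl group activates the fluoride, gives the diaryl ether aldehyde alcohol F2.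
- PPh3·HBr in refluxing MeCN gives the formyl phosphonium bromide F3.
- Slow addition of F3 to NaOMe in CH2Cl2 at high dilution generates the formyl ylide F4, which closes the ring by intramolecular Wittig olefination to the macrocyclic stilbene F5.
- Hydrogenation (H2, Pd/C, EtOAc) gives the macrocyclic trimethyl ether F6, and BBr3 in CH2Cl2 cleaves all three methyl ethers to 21.

**2. Step 10 (diazotisation in the presence of the free ring D phenol).**

- What may go wrong: C-nitrosation of the unprotected ring D phenol, azo coupling to it during neutralisation, or thermal or photochemical loss of nitrogen while the diazide is handled.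
- Fallback: it sets out from 15 and comes back at 17, with the ring D oxygen masked during nitrosation and neutralisation.
- TBSCl and imidazole in DMF convert both phenols of 15 into the bis(silyl ether) amine F7.
- Isoamyl nitrite and HCl in EtOH–THF at −5 °C give the silyloxy diazonium chloride F8.
- The silyl ether beside the diazonium group in F8 belongs to a phenol about six pKa units more acidic than the ring D phenol. It should therefore be hydrolysed selectively in the cold bicarbonate work-up to the ring D silyl ether diazide F9.
- HF·pyridine in THF at 0 °C in the dark, an acidic fluoride source that never releases a phenoxide, followed by cold bicarbonate, unmasks ring D and gives 17.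

**3. Step 3 (Wittig olefination of the unprotected phenolic aldehyde).**

- What may go wrong: proton transfer from the phenol to the ylide, precipitation of the aldehyde as its phenoxide salt, and a resulting stalled olefination.
- Fallback: it sets out from 4 and comes back at 8, with the phenol masked and the deprotection merged into the ether formation.
- TBSCl and imidazole in DMF give the silyl ether aldehyde F10.
- Wittig olefination with ylide 5 (from 3 and one equivalent of KOtBu, THF) gives the silyl ether stilbene F11.
- CsF with 7 in DMF at 80 °C triggers a desilylative SNAr in which the liberated phenoxide displaces the fluoride of 7 and the fluoride released carries the chain on, giving 8 directly.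

**Further compounds**

F1 | step 11 | 2-[2-(3-[4-(hydroxymethyl)phenoxy]-4,5-dimethoxyphenyl)ethyl]phenol | COc1cc(CCc2ccccc2O)cc(Oc2ccc(CO)cc2)c1OC
F2 | step 11 | 2-{2-[2-(3-[4-(hydroxymethyl)phenoxy]-4,5-dimethoxyphenyl)ethyl]phenoxy}-3-methoxybenzaldehyde | COc1cc(CCc2ccccc2Oc2c(C=O)cccc2OC)cc(Oc2ccc(CO)cc2)c1OC
F3 | step 11 | formyl phosphonium bromide derived from F2 | COc1cc(CCc2ccccc2Oc2c(C=O)cccc2OC)cc(Oc2ccc(C[P+](c3ccccc3)(c3ccccc3)c3ccccc3)cc2)c1OC.[Br-]
F4 | step 11 | formyl ylide derived from F3 | COc1cc(CCc2ccccc2Oc2c(C=O)cccc2OC)cc(Oc2ccc(C=P(c3ccccc3)(c3ccccc3)c3ccccc3)cc2)c1OC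
F5 | step 11 | macrocyclic stilbene trimethyl ether (drawn E) | COc1cc2cc(c1OC)Oc1ccc(cc1)/C=C/c1cccc(OC)c1Oc1ccccc1CC2
F6 | step 11 | macrocyclic trimethyl ether of the target | COc1cc2cc(c1OC)Oc1ccc(cc1)CCc1cccc(OC)c1Oc1ccccc1CC2
F7 | step 10 | bis(tert-butyldimethylsilyl) ether of 15 | COc1cc(CCc2ccccc2O[Si](C)(C)C(C)(C)C)cc(Oc2ccc(CCc3cccc(O[Si](C)(C)C(C)(C)C)c3N)cc2)c1OC
F8 | step 10 | silyloxy diazonium chloride derived from F7 | COc1cc(CCc2ccccc2O[Si](C)(C)C(C)(C)C)cc(Oc2ccc(CCc3cccc(O[Si](C)(C)C(C)(C)C)c3[N+]#N)cc2)c1OC.[Cl-]
F9 | step 10 | ring D tert-butyldimethylsilyl ether of 17 | [N-]=[N+]=C1C(=O)C=CC=C1CCc1ccc(cc1)Oc1cc(CCc2ccccc2O[Si](C)(C)C(C)(C)C)cc(OC)c1OC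
F10 | step 3 | 3-(tert-butyldimethylsilyloxy)-4,5-dimethoxybenzaldehyde | COc1cc(C=O)cc(O[Si](C)(C)C(C)(C)C)c1OC
F11 | step 3 | tert-butyldimethylsilyl ether of 6 | COc1cc(/C=C/c2ccccc2OCc2ccccc2)cc(O[Si](C)(C)C(C)(C)C)c1OC
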